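**Plan**

- Numbering: lactone ring O1, C2–C6; side chain C1′–C21′. Retrosynthesis first removes the three O-protecting groups and reaches the lactone from its 2-pyranone (one extra unsaturation, C5=C6). It then cuts C3–C4 and C5–C6 together, which takes C4–C5 out as acetylene and rejoins C3 to C6 in a β-keto ester. Last it cuts the aldol bonds C1′–C2′ and C5′–C6′.
- Enabling feature: in the ring, carbonyl C2 and carbinol C6 are 1,5-related across C3–C4–C5. Without C4–C5 they are the 1,3-dicarbonyl unit C2–C3–C6, the same group that each acetoacetate aldol leaves at the chain end.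
- Forward: hexadecanal + acetoacetate dienolate → δ-hydroxy-β-keto ester → syn-diol → acetonide → aldehyde → second acetoacetate aldol → silyl ether → acetylene insertion into C3–C6 with closure of the 2-pyranone (the only ring of the target) → hydrogenation of C5=C6 → deprotection.
- Stereochemistry: C6′ and C2′ from one Ti(OiPr)4/(S)-BINOL catalyst used twice, C4′ from boron-chelate-controlled 1,3-syn reduction, C6 from a Ru–bisphosphine hydrogenation of the pyranone (catalyst control). The target is the all-syn compound (6S,2′R,4′R,6′R).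

Key step: step 7

Assumption: the facial sense of the (S)-BINOL catalyst (steps 1 and 5) and of the (S)-bisphosphine (step 8) is taken by analogy with simple aldehydes and 6-alkyl-2-pyranones; if a first run shows the opposite sense, the other ligand antipode is used.

**Route**

Step 1
Reactants: 1 hexadecanal; 2 1-methoxy-1,3-bis(trimethylsilyloxy)buta-1,3-diene
Product: 4 methyl (5R)-5-hydroxy-3-oxoicosanoate, via bis-TMS aldol adduct 3 (not isolated)
Conditions: Ti(OiPr)4 (10 mol %), (S)-BINOL (10 mol %), 4 Å MS, THF, −78 °C to rt; then TFA, wet THF, 0 °C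
Reagents that add atoms: 1-methoxy-1,3-bis(trimethylsilyloxy)buta-1,3-diene (2), C=C(O[Si](C)(C)C)C=C(OC)O[Si](C)(C)C
Why: Catalytic enantioselective vinylogous Mukaiyama aldol reaction in which the γ-carbon of the silyl dienolate should add to the Si face of the aldehyde bound to the chiral titanium BINOLate, setting C5 as R, after which acid removes both TMS groups.

Step 2
Reactants: 4 methyl (5R)-5-hydroxy-3-oxoicosanoate
Product: 6 methyl (3R,5R)-3,5-dihydroxyicosanoate, via diethylboron chelate 5 (not isolated)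
Conditions: Et2BOMe (1.1 equiv), THF/MeOH 4:1, −78 °C; NaBH4; then MeOH co-evaporation (boron leaves as Et2BOMe)
Reagents that add atoms: none
Why: Narasaka–Prasad reduction, in which the boron chelate 5 holds the β-hydroxy ketone in a half-chair and external hydride adds axially, so the new C3 carbinol (R) should be 1,3-syn under substrate control.

Step 3
Reactants: 6 methyl (3R,5R)-3,5-dihydroxyicosanoate; 7 2,2-dimethoxypropane
Product: 8 methyl 2-[(4R,6R)-2,2-dimethyl-6-pentadecyl-1,3-dioxan-4-yl]acetate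
Conditions: 2,2-dimethoxypropane, PPTS (cat.), CH2Cl2, rt
Reagents that add atoms: 2,2-dimethoxypropane (7), COC(C)(C)OC
Why: Acid-catalysed transketalisation closes the syn-1,3-diol to a six-membered acetonide whose chair carries both side chains equatorial, and no stereocentre is touched.

Step 4
Reactants: 8 methyl 2-[(4R,6R)-2,2-dimethyl-6-pentadecyl-1,3-dioxan-4-yl]acetate
Product: 9 2-[(4R,6R)-2,2-dimethyl-6-pentadecyl-1,3-dioxan-4-yl]acetaldehyde
Conditions: iBu2AlH (1.05 equiv), CH2Cl2, −78 °C; then MeOH, aq. potassium sodium tartrate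
Reagents that add atoms: none
Why: Partial reduction of a methyl ester, in which the aluminium hemiacetal is stable at −78 °C and releases the aldehyde only on work-up; the β-alkoxy centre cannot epimerise.

Step 5
Reactants: 9 2-[(4R,6R)-2,2-dimethyl-6-pentadecyl-1,3-dioxan-4-yl]acetaldehyde; 2 1-methoxy-1,3-bis(trimethylsilyloxy)buta-1,3-diene
Product: 11 methyl (5R)-6-[(4S,6R)-2,2-dimethyl-6-pentadecyl-1,3-dioxan-4-yl]-5-hydroxy-3-oxohexanoate, via bis-TMS aldol adduct 10 (not isolated)
Conditions: Ti(OiPr)4 (20 mol %), (S)-BINOL (20 mol %), 4 Å MS, THF, −78 °C to rt; then TFA, wet THF, −78 to 0 °C (brief)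
Reagents that add atoms: 1-methoxy-1,3-bis(trimethylsilyloxy)buta-1,3-diene (2), C=C(O[Si](C)(C)C)C=C(OC)O[Si](C)(C)C
Why: Second use of the same vinylogous Mukaiyama aldol reaction and catalyst antipode, in which Si-face attack should set the new carbinol (hexanoate C5, R) syn to the ring oxygen on the dioxane C4 under catalyst control, against the weak 1,3-anti preference of the β-alkoxy aldehyde.

Step 6
Reactants: 11 methyl (5R)-6-[(4S,6R)-2,2-dimethyl-6-pentadecyl-1,3-dioxan-4-yl]-5-hydroxy-3-oxohexanoate; 12 tert-butyldimethylsilyl chloride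
Product: 13 methyl (5R)-5-[(tert-butyldimethylsilyl)oxy]-6-[(4R,6R)-2,2-dimethyl-6-pentadecyl-1,3-dioxan-4-yl]-3-oxohexanoate
Conditions: TBSCl, imidazole, DMF, rt
Reagents that add atoms: tert-butyldimethylsilyl chloride (12), CC(C)(C)[Si](C)(C)Cl
Why: Standard silylation of the secondary alcohol, which blocks lactonisation of the δ-hydroxy-β-keto ester; imidazole is too weak a base for enol silylation or β-elimination.

Step 7
Reactants: 13 methyl (5R)-5-[(tert-butyldimethylsilyl)oxy]-6-[(4R,6R)-2,2-dimethyl-6-pentadecyl-1,3-dioxan-4-yl]-3-oxohexanoate; 14 acetylene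
Product: 16 6-[(2R)-2-[(tert-butyldimethylsilyl)oxy]-3-[(4R,6R)-2,2-dimethyl-6-pentadecyl-1,3-dioxan-4-yl]propyl]-2H-pyran-2-one, via (Z)-keto enoate 15 (not isolated)
Conditions: [ReBr(CO)3(thf)]2 (5 mol %), 4 Å MS, HC≡CH (1 atm), toluene, 50 °C; then Ar purge, 110 °C
Reagents that add atoms: acetylene (14), C#C
Why: Proposed new method: the monovalent rhenium fragment ReBr(CO)3 binds the enol of 13 through both carbonyl oxygens together with acetylene, C3 adds to the coordinated alkyne, the resulting cis-alkenylrhenium carbon (C5) adds to the chelated C6 ketone, and the strained cyclobutenolate opens by retro-aldol cleavage of the old C3–C6 bond to give 15, so that C3–C4 and C5–C6 form in one catalytic event. The closest known reaction type is the ReBr(CO)3- or MnBr(CO)5-catalysed insertion of substituted alkynes into the C(α)–C(acyl) bond of simple β-keto esters, which ends in 2-pyranones, and the related acyl-alkylation of arynes; parent acetylene and a substrate with silyl ether and acetal groups go beyond that scope. Two rings close: the transient four-membered carbocycle by 4-exo-trig addition of C5 to the C6 carbonyl, and the pyranone by 6-exo-trig attack of the C6 dienol oxygen on the ester carbon C2 with loss of methanol, the latter driven by the aromatic character of the 2-pyranone. No stereocentre is formed, because C6 becomes sp2 and is set in step 8, and the three existing centres lie outside the reacting atoms. The step needs C–C insertion to outrun simple vinylation at C3 and a second acetylene uptake by the pyranone (Diels–Alder addition with loss of CO2): the 1,3-dicarbonyl chelate holds the alkenylrhenium next to C6, the molecular sieves bind methanol, and acetylene is purged before the mixture is heated. The neutral medium should spare the TBS ether and the acetonide and avoid β-elimination of the silyloxy group next to the ketone.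

Step 8
Reactants: 16 6-[(2R)-2-[(tert-butyldimethylsilyl)oxy]-3-[(4R,6R)-2,2-dimethyl-6-pentadecyl-1,3-dioxan-4-yl]propyl]-2H-pyran-2-one
Product: 17 (6S)-6-[(2R)-2-[(tert-butyldimethylsilyl)oxy]-3-[(4R,6R)-2,2-dimethyl-6-pentadecyl-1,3-dioxan-4-yl]propyl]-5,6-dihydro-2H-pyran-2-one
Conditions: H2 (60 bar), Ru(OAc)2[(S)-MeO-BIPHEP] (2 mol %), HBF4·OEt2 (4 mol %), iPrOH/CH2Cl2, 50 °C
Reagents that add atoms: none
Why: Asymmetric hydrogenation of a 2-pyranone with a cationic divalent ruthenium bisphosphine catalyst, in which the endocyclic enol-ester bond C5=C6 is the one that chelates and should be reduced, the conjugated C3=C4 bond should be left, and the ligand antipode fixes C6 as S (catalyst control).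

Step 9
Reactants: 17 (6S)-6-[(2R)-2-[(tert-butyldimethylsilyl)oxy]-3-[(4R,6R)-2,2-dimethyl-6-pentadecyl-1,3-dioxan-4-yl]propyl]-5,6-dihydro-2H-pyran-2-one
Product: 18 (6S)-6-[(2R,4R,6R)-2,4,6-trihydroxyhenicosyl]-5,6-dihydro-2H-pyran-2-one
Conditions: 48% aq. HF, MeCN/CH2Cl2, 0 °C to rt
Reagents that add atoms: none
Why: Acidic global deprotection, in which HF cleaves the TBS ether and the aqueous acid hydrolyses the acetonide; the reaction is stopped at full conversion so that the freed 2′-hydroxyl does not add to C4 of the unsaturated lactone.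

**Compound list**

1 | hexadecanal | CCCCCCCCCCCCCCCC=O | starting material
2 | 1-methoxy-1,3-bis(trimethylsilyloxy)buta-1,3-diene | C=C(O[Si](C)(C)C)C=C(OC)O[Si](C)(C)C | starting material
3 | methyl (5R)-3,5-bis(trimethylsilyloxy)icos-2-enoate (enol ether geometry not defined) | CCCCCCCCCCCCCCC[C@@H](O[Si](C)(C)C)CC(O[Si](C)(C)C)=CC(=O)OC | intermediate (not isolated)
4 | methyl (5R)-5-hydroxy-3-oxoicosanoate | CCCCCCCCCCCCCCC[C@@H](O)CC(=O)CC(=O)OC | intermediate
5 | methyl (5R)-5-[(diethylboranyl)oxy]-3-oxoicosanoate (boron chelated by the C3 carbonyl oxygen) | CCCCCCCCCCCCCCC[C@@H](OB(CC)CC)CC(=O)CC(=O)OC | intermediate (not isolated)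
6 | methyl (3R,5R)-3,5-dihydroxyicosanoate | CCCCCCCCCCCCCCC[C@@H](O)C[C@@H](O)CC(=O)OC | intermediate
7 | 2,2-dimethoxypropane | COC(C)(C)OC | starting material
8 | methyl 2-[(4R,6R)-2,2-dimethyl-6-pentadecyl-1,3-dioxan-4-yl]acetate | CCCCCCCCCCCCCCC[C@@H]1C[C@H](CC(=O)OC)OC(C)(C)O1 | intermediate
9 | 2-[(4R,6R)-2,2-dimethyl-6-pentadecyl-1,3-dioxan-4-yl]acetaldehyde | CCCCCCCCCCCCCCC[C@@H]1C[C@H](CC=O)OC(C)(C)O1 | intermediate
10 | methyl (5R)-6-[(4R,6R)-2,2-dimethyl-6-pentadecyl-1,3-dioxan-4-yl]-3,5-bis(trimethylsilyloxy)hex-2-enoate (enol ether geometry not defined) | CCCCCCCCCCCCCCC[C@@H]1C[C@H](C[C@@H](O[Si](C)(C)C)CC(O[Si](C)(C)C)=CC(=O)OC)OC(C)(C)O1 | intermediate (not isolated)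
11 | methyl (5R)-6-[(4S,6R)-2,2-dimethyl-6-pentadecyl-1,3-dioxan-4-yl]-5-hydroxy-3-oxohexanoate (the dioxane C4 is the same centre as in 9; only its CIP descriptor changes) | CCCCCCCCCCCCCCC[C@@H]1C[C@H](C[C@@H](O)CC(=O)CC(=O)OC)OC(C)(C)O1 | intermediate
12 | tert-butyldimethylsilyl chloride | CC(C)(C)[Si](C)(C)Cl | starting material
13 | methyl (5R)-5-[(tert-butyldimethylsilyl)oxy]-6-[(4R,6R)-2,2-dimethyl-6-pentadecyl-1,3-dioxan-4-yl]-3-oxohexanoate | CCCCCCCCCCCCCCC[C@@H]1C[C@H](C[C@@H](O[Si](C)(C)C(C)(C)C)CC(=O)CC(=O)OC)OC(C)(C)O1 | intermediate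
14 | acetylene | C#C | starting material
15 | methyl (3Z,7R)-7-[(tert-butyldimethylsilyl)oxy]-8-[(4R,6R)-2,2-dimethyl-6-pentadecyl-1,3-dioxan-4-yl]-5-oxooct-3-enoate | CCCCCCCCCCCCCCC[C@@H]1C[C@H](C[C@@H](O[Si](C)(C)C(C)(C)C)CC(=O)/C=C\CC(=O)OC)OC(C)(C)O1 | intermediate (not isolated)
16 | 6-[(2R)-2-[(tert-butyldimethylsilyl)oxy]-3-[(4R,6R)-2,2-dimethyl-6-pentadecyl-1,3-dioxan-4-yl]propyl]-2H-pyran-2-one | CCCCCCCCCCCCCCC[C@@H]1C[C@H](C[C@@H](O[Si](C)(C)C(C)(C)C)CC2=CC=CC(=O)O2)OC(C)(C)O1 | intermediate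
17 | (6S)-6-[(2R)-2-[(tert-butyldimethylsilyl)oxy]-3-[(4R,6R)-2,2-dimethyl-6-pentadecyl-1,3-dioxan-4-yl]propyl]-5,6-dihydro-2H-pyran-2-one | CCCCCCCCCCCCCCC[C@@H]1C[C@H](C[C@@H](O[Si](C)(C)C(C)(C)C)C[C@@H]2CC=CC(=O)O2)OC(C)(C)O1 | intermediate
18 | (6S)-6-[(2R,4R,6R)-2,4,6-trihydroxyhenicosyl]-5,6-dihydro-2H-pyran-2-one | CCCCCCCCCCCCCCC[C@@H](O)C[C@@H](O)C[C@@H](O)C[C@@H]1CC=CC(=O)O1 | target

**Totals**

Total step count: 9. Longest linear sequence: 9 steps (fully linear from hexadecanal 1).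

**Steps most likely to fail**

1. Step 7 (Proposed new method). The reaction may stop at simple vinylation of C3 because the alkenylrhenium does not add to the C6 ketone, acetylene may oligomerise on the metal, or the pyranone may take up a second acetylene and lose CO2. The fallback uses known chemistry, sets out from 11 and returns at 18.
   - Narasaka–Prasad reduction (Et2BOMe, NaBH4, THF/MeOH, −78 °C) should give the syn-diol ester methyl (3R,5S)-6-[(4S,6R)-2,2-dimethyl-6-pentadecyl-1,3-dioxan-4-yl]-3,5-dihydroxyhexanoate F1.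
   - 2,2-Dimethoxypropane/PPTS should give the bis-acetonide ester methyl 2-[(4R,6R)-6-{[(4R,6R)-2,2-dimethyl-6-pentadecyl-1,3-dioxan-4-yl]methyl}-2,2-dimethyl-1,3-dioxan-4-yl]acetate F2.
   - iBu2AlH at −78 °C should give the bis-acetonide aldehyde 2-[(4R,6R)-6-{[(4R,6R)-2,2-dimethyl-6-pentadecyl-1,3-dioxan-4-yl]methyl}-2,2-dimethyl-1,3-dioxan-4-yl]acetaldehyde F3.
   - Still–Gennari olefination ((CF3CH2O)2P(O)CH2CO2Me, KN(SiMe3)2, 18-crown-6, THF, −78 °C) should give the Z-enoate methyl (2Z)-4-[(4S,6S)-6-{[(4R,6R)-2,2-dimethyl-6-pentadecyl-1,3-dioxan-4-yl]methyl}-2,2-dimethyl-1,3-dioxan-4-yl]but-2-enoate F4.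
   - Aqueous acetic acid at 60 °C should remove both acetonides and let the δ-hydroxy Z-enoate lactonise to 18.

2. Step 8. The catalyst may go on to reduce the C3=C4 bond, or may add hydrogen to C6 with poor facial selectivity. The fallback sets out from 15 (isolated when step 7 is stopped before heating) and returns at 17.
   - Corey–Bakshi–Shibata reduction ((S)-Me-CBS oxazaborolidine, catecholborane, toluene, −78 °C, alkenyl group as the larger substituent) should give the allylic alcohol methyl (3Z,5R,7S)-7-[(tert-butyldimethylsilyl)oxy]-8-[(4R,6R)-2,2-dimethyl-6-pentadecyl-1,3-dioxan-4-yl]-5-hydroxyoct-3-enoate F5.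
   - With PPTS in CH2Cl2 this should lactonise to the β,γ-unsaturated lactone (6R)-6-[(2R)-2-[(tert-butyldimethylsilyl)oxy]-3-[(4R,6R)-2,2-dimethyl-6-pentadecyl-1,3-dioxan-4-yl]propyl]-3,6-dihydro-2H-pyran-2-one F6.
   - DBU in CH2Cl2 at rt should move the double bond into conjugation to give 17.

3. Step 5. The catalyst may fail to override the 1,3-anti bias of the chiral aldehyde (mismatched double diastereodifferentiation), or the acetonide may be lost during acidic desilylation. The fallback sets out from 9 and returns at 11.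
   - Nagao acetate aldol reaction with N-acetyl-(4R)-4-benzyl-1,3-thiazolidine-2-thione (TiCl4, iPr2NEt, CH2Cl2, −78 °C) should give, under auxiliary control, the aldol adduct (3R)-1-[(4R)-4-benzyl-2-thioxo-1,3-thiazolidin-3-yl]-4-[(4S,6R)-2,2-dimethyl-6-pentadecyl-1,3-dioxan-4-yl]-3-hydroxybutan-1-one F7; the sense of induction is assigned by analogy.
   - Displacement of the auxiliary with KO2CCH2CO2Me, MgCl2 and imidazole in THF, with decarboxylation, should give 11.

Further compounds
F1 | step 7 | methyl (3R,5S)-6-[(4S,6R)-2,2-dimethyl-6-pentadecyl-1,3-dioxan-4-yl]-3,5-dihydroxyhexanoate | CCCCCCCCCCCCCCC[C@@H]1C[C@H](C[C@@H](O)C[C@@H](O)CC(=O)OC)OC(C)(C)O1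
F2 | step 7 | methyl 2-[(4R,6R)-6-{[(4R,6R)-2,2-dimethyl-6-pentadecyl-1,3-dioxan-4-yl]methyl}-2,2-dimethyl-1,3-dioxan-4-yl]acetate | CCCCCCCCCCCCCCC[C@@H]1C[C@H](C[C@@H]2C[C@H](CC(=O)OC)OC(C)(C)O2)OC(C)(C)O1
F3 | step 7 | 2-[(4R,6R)-6-{[(4R,6R)-2,2-dimethyl-6-pentadecyl-1,3-dioxan-4-yl]methyl}-2,2-dimethyl-1,3-dioxan-4-yl]acetaldehyde | CCCCCCCCCCCCCCC[C@@H]1C[C@H](C[C@@H]2C[C@H](CC=O)OC(C)(C)O2)OC(C)(C)O1
F4 | step 7 | methyl (2Z)-4-[(4S,6S)-6-{[(4R,6R)-2,2-dimethyl-6-pentadecyl-1,3-dioxan-4-yl]methyl}-2,2-dimethyl-1,3-dioxan-4-yl]but-2-enoate | CCCCCCCCCCCCCCC[C@@H]1C[C@H](C[C@@H]2C[C@H](C/C=C\C(=O)OC)OC(C)(C)O2)OC(C)(C)O1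
F5 | step 8 | methyl (3Z,5R,7S)-7-[(tert-butyldimethylsilyl)oxy]-8-[(4R,6R)-2,2-dimethyl-6-pentadecyl-1,3-dioxan-4-yl]-5-hydroxyoct-3-enoate | CCCCCCCCCCCCCCC[C@@H]1C[C@H](C[C@@H](O[Si](C)(C)C(C)(C)C)C[C@@H](O)/C=C\CC(=O)OC)OC(C)(C)O1
F6 | step 8 | (6R)-6-[(2R)-2-[(tert-butyldimethylsilyl)oxy]-3-[(4R,6R)-2,2-dimethyl-6-pentadecyl-1,3-dioxan-4-yl]propyl]-3,6-dihydro-2H-pyran-2-one | CCCCCCCCCCCCCCC[C@@H]1C[C@H](C[C@@H](O[Si](C)(C)C(C)(C)C)C[C@@H]2C=CCC(=O)O2)OC(C)(C)O1
F7 | step 5 | (3R)-1-[(4R)-4-benzyl-2-thioxo-1,3-thiazolidin-3-yl]-4-[(4S,6R)-2,2-dimethyl-6-pentadecyl-1,3-dioxan-4-yl]-3-hydroxybutan-1-one | CCCCCCCCCCCCCCC[C@@H]1C[C@H](C[C@@H](O)CC(=O)N2[C@H](Cc3ccccc3)CSC2=S)OC(C)(C)O1
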